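## Structural features

The target is a 1-aryltetralin. Ring A is a benzene ring (C4a, C5–C8, C8a) with methoxy groups on C6 and C8 and a hydroxyl on C7, fused to the saturated ring B (C1–C4). C1 bears a 4-hydroxy-3,5-dimethoxyphenyl ring (ring C), and C2 and C3 each bear a hydroxymethyl group. C1 (S), C2 (R) and C3 (R) are contiguous and each is trans to its neighbour, so the aryl on C1 and the hydroxymethyl on C3 share one face. None of these centres is next to a carbonyl group in the target, so a wrong centre cannot be repaired at the end and must be corrected at an earlier oxidation level. The fragile parts are the two free 2,6-dimethoxyphenols (easily oxidised by peracid, air or base), the doubly benzylic C1–H and the electron-rich rings. The real difficulty is absolute control of three adjacent carbon-substituted centres, one of them (C1) pressed against the C8 methoxy group, on a ring with no heteroatom handle. The key step exploits the ortho relationship of C8a and C4a on ring A: C1 and C2 are the two carbons of an aryl ynoate on C8a, C3 is the β-carbon of an enone hung on C4a through C4, and one catalytic event joins ring C to C1 and C2 to C3.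

## Logic of the disconnections

20 from 19. The two aryl O–isopropyl bonds are cut last. The phenols must stay masked through the peracid step, and the mask must outlast a pressure hydrogenation, which benzyl ethers would not; isopropyl ethers tolerate every step and can be removed next to methyl ethers. The forward step must dealkylate two secondary ethers without touching four methyl ethers or the diol.

19 from 18. No skeletal bond is cut: both hydroxymethyl groups are traced to carboxyl-level oxygen, a methyl ester on C2 and an acetate on the C3 arm. One hydride reduction unmasks both. It must be faster than any epimerisation at C2, which is the thermodynamic centre by then anyway.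

18 from 17. The CH2–O bond of the acetate is traced back to a CH2–C(=O) bond, so the C3 arm becomes a 2-oxopropyl group. This links the target's oxidation pattern to an enone conjugate-addition product. The forward oxygen insertion must migrate the primary carbon rather than the methyl and must spare the alkoxyarenes, which is why the phenols are still etherified.

17 from 14. Only the configuration at C2 changes. A syn hydrogenation cannot deliver trans C1/C2, so C2 is set thermodynamically through the ester enolate. The keto ester is a 5-oxohexanoate, which alkoxide would close to a cyclohexane-1,3-dione by Claisen condensation. The ketone is therefore masked in the same flask as the dimethyl ketal 15, epimerised to 16 and unmasked to 17.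

14 from 13. The C1–H and C2–H bonds are removed, returning the C1=C2 alkene. Two stereocentres vanish and only C3 remains. The forward hydrogenation must add both hydrogens to the face opposite the C3 arm, which fixes C1, and must leave the aryl ethers and ketone alone.

13 from 7 and 12. C1–C1' and C2–C3 are cut together. This removes ring B, the pendant ring and the last stereocentre, leaving an achiral ynoate–enone and an arylboronic acid. The forward step must place the aryl on C1, bring the metal at C2 to the side of ring A, and select one face of the enone.

7 from 5 and 6. The C8a–C(sp) bond is cut. The sensitive ynoate is introduced last, after the metathesis with which it would interfere. The aryl halide is an iodide because the position is flanked on both sides and the ring is electron-rich; the coupling must be mild enough to leave the enone and its doubly activated C4 methylene untouched.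

5 from 4. The C8a–I bond is cut. The two free ring positions of 4 are equivalent and activated by ortho and para methoxy groups, so regiochemistry is not an issue. The iodination follows the metathesis so that no electron-rich alkene is present when the iodonium source is used.

4 from 2 and 3. The enone C=C is cut. An allylarene and 3 give the (E)-enone arm in one step, avoiding a benzaldehyde homologation and a labile arylacetaldehyde. The forward step must be E-selective and must not isomerise the allyl group.

2 from 1. The O–isopropyl bond is cut; 1 already holds the whole ring A substitution pattern and the three-carbon arm.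

12 from 9 and 9 from 8. The C–B bond and then the O–isopropyl bond are cut. Halogen–lithium exchange and borylation need the phenol masked first.

## Other disconnections considered

Alternative 1: The cut is C2–C3 together with C1–C8a. The precursor is A2, two 4-hydroxy-3,5-dimethoxycinnamoyl units joined as esters through an anti-1,3-diol tether (the enantiomer that gives the required C1 and C2 configurations). A laccase with O2 would oxidise both phenols, the two side-chain radicals would couple to form C2–C3, and the ring of one unit would add through C8a to the quinone methide carbon of the other, giving the bridged dihydronaphthalene A1.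
- In its favour: ring B and both ring-B bonds form in one operation from a symmetrical, unprotected precursor. The oxygenation pattern of both rings is inherent. Both future hydroxymethyl carbons are already at ester level, so no carbon has to be excised. On step economy, protecting-group economy and atom economy it is better than the chosen plan.
- Against it: phenoxyl radical coupling has several competing modes (C–O coupling, oligomers, trapping of the quinone methides by water). The C2–C3 bond would form inside a nine-membered diester ring. Absolute configuration would rest on relay from two remote tether stereocentres, not on a catalyst bound at the reacting carbon. The product phenols remain substrates for the oxidant.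
- Comparison: it sets C1 and C2 in the cascade and leaves C3 to a later hydrogenation of a trisubstituted alkene, which is easier than the tetrasubstituted alkene of 13. The chosen plan does the opposite, setting C3 catalytically and deriving C1 and C2 from it. The two are equal in leaving part of the stereotriad to later steps; the chosen plan is the more predictable in absolute control.

Alternative 2: The cut is C4–C4a. The precursor is A4, an acyclic diarylmethane with C1 and C2 already set and two identical CH2OTs arms on C3. Base would generate the ring A phenoxide, whose para carbon C4a would displace one tosylate, closing ring B and making C3 stereogenic to give A3.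
- In its favour: it uses the innate nucleophilicity of the phenol para position and needs no metal or ligand. The phenols stay free. The two arms are chemically identical, so the choice is made only by the chair-like closure, which should put the remaining arm equatorial and so trans. Both hydroxymethyl carbons are at the correct oxidation level throughout, so hydrogenation, epimerisation and oxygen insertion are all avoided. On these points it is better than the chosen plan.
- Against it: ring C also carries a free phenoxide, and its para carbon can attack the same arms to close a five-membered spiro-dienone, a mode that is usually faster than six-ring closure. The leftover tosylate must still be exchanged for hydroxyl at a β-branched carbon. Most of the difficulty moves into A4: a diarylmethine stereocentre between two similar electron-rich rings next to C2 has to be made in acyclic form, and ring A must be a less accessible 1,2,3,4-tetrasubstituted arene.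
- Comparison: the key step forms one bond and one stereocentre, against two bonds and one stereocentre in the chosen plan. It is equal in creating C3 during ring closure, shorter after the key step, and probably longer and less convergent before it.

Alternative 3: The cut is C1–C2. The precursor is A6, a p-hydroxybenzhydrol on C8a with a β-branched aldehyde chain on C4a that already carries C3. Acid would ionise the benzhydrol to a p-quinone methide at C1, a secondary amine would turn the aldehyde into an enamine, and the enamine α-carbon C2 would add 1,6 to C1, giving the all-trans aldehyde A5.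
- In its favour: two stereocentres (C1 and C2) are set during ring closure, and the aldehyde α-centre can equilibrate to the trans arrangement. The product is only a hydride reduction, a desilylation and a hydrogenolysis away from the target. No hindered alkene has to be hydrogenated and no carbon excised. After the key step it is better than the chosen plan.
- Against it: C3 must be made beforehand by a separate asymmetric operation on an acyclic chain. The bond forms at a diaryl carbon flanked by a doubly ortho-substituted ring. The C1/C3 relationship depends on a 1,3-interaction in the closing ring, or on a chiral amine that must match the substrate. The quinone methide can be trapped by other nucleophiles, and the enamine can undergo self-aldol reaction.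
- Comparison: one bond and two stereocentres, against two bonds and one stereocentre. The mechanism is polar organocatalysis, against an organonickel cascade. Overall step count is probably comparable. The chosen plan is more convergent, because ring C arrives as a simple boronic acid in the key step and the only chiral input is a catalytic ligand acting on the achiral 7.

Key step: step 7

Remark on the chemistry: atom labels follow the tetralin frame of the target (C1 aryl-bearing, C4 benzylic CH2, C4a and C8a the fusion carbons of ring A), and the phosphinooxazoline enantiomer that leads to (3S)-13 is chosen by trial.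

## Route

Step 1
Reactants: 1 4-allyl-2,6-dimethoxyphenol
Product: 2 5-allyl-1,3-dimethoxy-2-(propan-2-yloxy)benzene
Conditions: 2-bromopropane, K2CO3, DMF, 60 °C
Reagents that add atoms: 2-bromopropane, CC(C)Br
Why: Williamson etherification of the phenoxide in a dipolar aprotic solvent; carbonate is too weak a base to move the allyl double bond into conjugation.

Step 2
Reactants: 2 5-allyl-1,3-dimethoxy-2-(propan-2-yloxy)benzene; 3 methyl vinyl ketone
Product: 4 (3E)-5-[3,5-dimethoxy-4-(propan-2-yloxy)phenyl]pent-3-en-2-one
Conditions: 3 (3 equiv), second-generation Hoveyda–Grubbs catalyst (H2IMes)Cl2Ru=CH(C6H4-2-O-i-Pr) (3 mol%), 1,4-benzoquinone (10 mol%), CH2Cl2, 40 °C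
Reagents that add atoms: none
Why: Olefin cross-metathesis between a terminal allylarene, which homodimerises readily and reversibly, and an electron-poor enone, which does not, should be selective for the cross product and give the (E)-enone under thermodynamic control; benzoquinone suppresses ruthenium hydride isomerisation of the allyl group.

Step 3
Reactants: 4 (3E)-5-[3,5-dimethoxy-4-(propan-2-yloxy)phenyl]pent-3-en-2-one
Product: 5 (3E)-5-[2-iodo-3,5-dimethoxy-4-(propan-2-yloxy)phenyl]pent-3-en-2-one
Conditions: N-iodosuccinimide (1.05 equiv), CF3CO2H (cat.), MeCN, 0 °C to rt, dark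
Reagents that add atoms: N-iodosuccinimide, O=C1CCC(=O)N1I
Why: Electrophilic aromatic iodination; the only free ring positions are the two equivalent carbons ortho to the arm, each ortho and para to a methoxy group, and the enone alkene is too electron-poor to compete for the iodonium source.

Step 4
Reactants: 5 (3E)-5-[2-iodo-3,5-dimethoxy-4-(propan-2-yloxy)phenyl]pent-3-en-2-one; 6 methyl propiolate
Product: 7 methyl 3-{2,4-dimethoxy-6-[(2E)-4-oxopent-2-en-1-yl]-3-(propan-2-yloxy)phenyl}prop-2-ynoate
Conditions: 6 (3 equiv, added in portions), Pd(PPh3)2Cl2 (5 mol%), CuI (10 mol%), K2CO3 (2 equiv), THF, 50 °C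
Reagents that add atoms: none
Why: Sonogashira coupling; the iodide allows oxidative addition at a flanked, electron-rich position at moderate temperature, and an insoluble carbonate base in place of an amine avoids aza-Michael consumption of the propiolate and keeps the medium too weakly basic to shift the enone double bond.

Step 5
Reactants: 8 4-bromo-2,6-dimethoxyphenol
Product: 9 5-bromo-1,3-dimethoxy-2-(propan-2-yloxy)benzene
Conditions: 2-bromopropane, K2CO3, DMF, 60 °C
Reagents that add atoms: 2-bromopropane, CC(C)Br
Why: Williamson etherification as in step 1; the aryl bromide is inert under these conditions.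

Step 6
Reactants: 9 5-bromo-1,3-dimethoxy-2-(propan-2-yloxy)benzene
Product: 12 [3,5-dimethoxy-4-(propan-2-yloxy)phenyl]boronic acid, via aryllithium 10 (not isolated), via lithium aryltriisopropoxyborate 11 (not isolated)
Conditions: n-BuLi, THF, −78 °C; B(O-i-Pr)3, −78 °C to rt; 1 M HCl
Reagents that add atoms: triisopropyl borate, CC(C)OB(OC(C)C)OC(C)C; water, O
Why: Bromine–lithium exchange is fast at low temperature on this ring, the aryllithium is trapped by the borate ester as an ate complex, and aqueous acid hydrolyses the B–O-alkyl bonds to the boronic acid.

Step 7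
Reactants: 7 methyl 3-{2,4-dimethoxy-6-[(2E)-4-oxopent-2-en-1-yl]-3-(propan-2-yloxy)phenyl}prop-2-ynoate; 12 [3,5-dimethoxy-4-(propan-2-yloxy)phenyl]boronic acid
Product: 13 methyl (3S)-1-[3,5-dimethoxy-4-(propan-2-yloxy)phenyl]-6,8-dimethoxy-3-(2-oxopropyl)-7-(propan-2-yloxy)-3,4-dihydronaphthalene-2-carboxylate
Conditions: 12 (2 equiv), Ni(OAc)2·4H2O (10 mol%), Ph-PHOX (10 mol%; ligand enantiomer chosen for (3S)-13), CF3CH2OH, 80 °C
Reagents that add atoms: none
Why: Transmetalation of 12 to the phosphinooxazoline-bound divalent nickel acetate gives an arylnickel species that adds syn across the alkyne of 7, the aryl going to C1 (β to the ester) and nickel to C2, as in a conjugate arylation of an ynoate. The resulting alkenylnickel has the metal trans to ring A; it equilibrates through its O-bound nickel allenoate form to the isomer with nickel cis to ring A, and only that isomer can reach the enone, so the overall addition across C1=C2 is anti. Migratory insertion of the enone C=C into the C2–Ni bond (a 1,4-addition) forms C2–C3 and closes ring B in a 6-exo-trig mode with respect to the enone, leaving C1=C2 endocyclic; protonation of the nickel enolate by the solvent releases 13 and returns the catalyst with no change of oxidation state. The closest known reaction type is the nickel-catalysed enantioselective anti-carbometallative cyclisation of alkyne-tethered enones with arylboronic acids. The one new stereocentre, C3, is fixed in the insertion step, where the chiral P,N-ligand on nickel selects one face of the (E)-enone, so the alkene geometry set in step 2 is part of the stereocontrol. The step needs the aryl on C1 and not on C2, which would lead to a five-membered ring with an exocyclic alkene; the ester polarisation and the twisted, doubly ortho-substituted ring A, a poor stabiliser of nickel at C1, should secure this. It also needs ring closure to outrun protonolysis of the alkenylnickel, which the short ortho tether favours, and arylnickel addition to the ynoate ahead of the enone, which the greater reactivity of the ynoate should provide.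

Step 8
Reactants: 13 methyl (3S)-1-[3,5-dimethoxy-4-(propan-2-yloxy)phenyl]-6,8-dimethoxy-3-(2-oxopropyl)-7-(propan-2-yloxy)-3,4-dihydronaphthalene-2-carboxylate
Product: 14 methyl (1S,2R,3S)-1-[3,5-dimethoxy-4-(propan-2-yloxy)phenyl]-6,8-dimethoxy-3-(2-oxopropyl)-7-(propan-2-yloxy)-1,2,3,4-tetrahydronaphthalene-2-carboxylate (all-cis)
Conditions: H2 (50 bar), Pd(OH)2/C, EtOAc–AcOH, 40 °C
Reagents that add atoms: none
Why: Heterogeneous syn hydrogenation of the β,β-diaryl acrylate; the C3 arm sits pseudoaxial to avoid A(1,2) strain with the ester and screens one face, so both hydrogens should arrive anti to it, setting C1 as (S) and C2, for the moment, cis to both neighbours; isopropyl ethers and the aliphatic ketone are inert to palladium under these conditions.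

Step 9
Reactants: 14 methyl (1S,2R,3S)-1-[3,5-dimethoxy-4-(propan-2-yloxy)phenyl]-6,8-dimethoxy-3-(2-oxopropyl)-7-(propan-2-yloxy)-1,2,3,4-tetrahydronaphthalene-2-carboxylate (all-cis)
Product: 17 methyl (1S,2S,3S)-1-[3,5-dimethoxy-4-(propan-2-yloxy)phenyl]-6,8-dimethoxy-3-(2-oxopropyl)-7-(propan-2-yloxy)-1,2,3,4-tetrahydronaphthalene-2-carboxylate (all-trans), via cis dimethyl ketal 15 (not isolated), via trans dimethyl ketal 16 (not isolated)
Conditions: HC(OMe)3, TsOH·H2O (cat.), MeOH, rt; then NaOMe (4 equiv), MeOH, 65 °C; then 1 M HCl, THF–H2O, rt
Reagents that add atoms: methanol, CO (the two methoxy groups of 15 and 16); water, O (the ketone oxygen of 17)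
Why: Acid-catalysed ketalisation with the orthoformate as water scavenger masks the ketone, so methoxide cannot trigger the intramolecular Claisen condensation open to this 5-oxohexanoate; the ester α-carbon C2 then equilibrates through its enolate to the isomer trans to both neighbours, in which all three substituents can be equatorial, while C1 and C3 carry no acidic hydrogen; dilute acid returns the ketone.

Step 10
Reactants: 17 methyl (1S,2S,3S)-1-[3,5-dimethoxy-4-(propan-2-yloxy)phenyl]-6,8-dimethoxy-3-(2-oxopropyl)-7-(propan-2-yloxy)-1,2,3,4-tetrahydronaphthalene-2-carboxylate (all-trans)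
Product: 18 methyl (1S,2R,3R)-3-(acetoxymethyl)-1-[3,5-dimethoxy-4-(propan-2-yloxy)phenyl]-6,8-dimethoxy-7-(propan-2-yloxy)-1,2,3,4-tetrahydronaphthalene-2-carboxylate
Conditions: mCPBA (3 equiv), NaHCO3, CH2Cl2, rt to 40 °C
Reagents that add atoms: mCPBA, OOC(=O)c1cccc(Cl)c1
Why: Baeyer–Villiger oxidation; the primary carbon migrates in preference to methyl, so oxygen enters between the C3 methylene and the carbonyl, and the buffer and the etherified phenols keep the rings out of reach of the peracid; the C2 and C3 descriptors change from S to R only because substituent priorities change.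

Step 11
Reactants: 18 methyl (1S,2R,3R)-3-(acetoxymethyl)-1-[3,5-dimethoxy-4-(propan-2-yloxy)phenyl]-6,8-dimethoxy-7-(propan-2-yloxy)-1,2,3,4-tetrahydronaphthalene-2-carboxylate
Product: 19 {(1S,2R,3R)-1-[3,5-dimethoxy-4-(propan-2-yloxy)phenyl]-6,8-dimethoxy-7-(propan-2-yloxy)-1,2,3,4-tetrahydronaphthalene-2,3-diyl}dimethanol
Conditions: LiAlH4, THF, 0 °C to rt; aq. KNaC4H4O6
Reagents that add atoms: none
Why: Hydride reduction converts the methyl ester into the C2 hydroxymethyl group and cleaves the acetate to the C3 hydroxymethyl group in one operation; reduction is much faster than enolisation, and C2 is already in its thermodynamic configuration.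

Step 12
Reactants: 19 {(1S,2R,3R)-1-[3,5-dimethoxy-4-(propan-2-yloxy)phenyl]-6,8-dimethoxy-7-(propan-2-yloxy)-1,2,3,4-tetrahydronaphthalene-2,3-diyl}dimethanol
Product: 20 [(1S,2R,3R)-7-hydroxy-1-(4-hydroxy-3,5-dimethoxyphenyl)-3-(hydroxymethyl)-6,8-dimethoxy-1,2,3,4-tetrahydronaphthalen-2-yl]methanol
Conditions: BCl3 (6 equiv), CH2Cl2, −78 to 0 °C; then MeOH, H2O
Reagents that add atoms: none
Why: Lewis-acid dealkylation of aryl ethers; chloride attacks the secondary isopropyl carbon of the borane–ether complex far faster than a methyl group, so the flanking methoxy groups should survive at low temperature, and the two alcohols are only held as borates that methanol and water release.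

## Compound list

1 | 4-allyl-2,6-dimethoxyphenol | C=CCc1cc(OC)c(O)c(OC)c1 | starting material
2 | 5-allyl-1,3-dimethoxy-2-(propan-2-yloxy)benzene | C=CCc1cc(OC)c(OC(C)C)c(OC)c1 | intermediate
3 | methyl vinyl ketone (but-3-en-2-one) | C=CC(C)=O | starting material
4 | (3E)-5-[3,5-dimethoxy-4-(propan-2-yloxy)phenyl]pent-3-en-2-one | CC(=O)/C=C/Cc1cc(OC)c(OC(C)C)c(OC)c1 | intermediate
5 | (3E)-5-[2-iodo-3,5-dimethoxy-4-(propan-2-yloxy)phenyl]pent-3-en-2-one | CC(=O)/C=C/Cc1cc(OC)c(OC(C)C)c(OC)c1I | intermediate
6 | methyl propiolate | C#CC(=O)OC | starting material
7 | methyl 3-{2,4-dimethoxy-6-[(2E)-4-oxopent-2-en-1-yl]-3-(propan-2-yloxy)phenyl}prop-2-ynoate | COC(=O)C#Cc1c(C/C=C/C(C)=O)cc(OC)c(OC(C)C)c1OC | intermediate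
8 | 4-bromo-2,6-dimethoxyphenol | COc1cc(Br)cc(OC)c1O | starting material
9 | 5-bromo-1,3-dimethoxy-2-(propan-2-yloxy)benzene | COc1cc(Br)cc(OC)c1OC(C)C | intermediate
10 | [3,5-dimethoxy-4-(propan-2-yloxy)phenyl]lithium (not isolated) | [Li]c1cc(OC)c(OC(C)C)c(OC)c1 | intermediate
11 | lithium [3,5-dimethoxy-4-(propan-2-yloxy)phenyl]tris(propan-2-yloxy)borate (not isolated) | [Li+].CC(C)O[B-](OC(C)C)(OC(C)C)c1cc(OC)c(OC(C)C)c(OC)c1 | intermediate
12 | [3,5-dimethoxy-4-(propan-2-yloxy)phenyl]boronic acid | OB(O)c1cc(OC)c(OC(C)C)c(OC)c1 | intermediate
13 | methyl (3S)-1-[3,5-dimethoxy-4-(propan-2-yloxy)phenyl]-6,8-dimethoxy-3-(2-oxopropyl)-7-(propan-2-yloxy)-3,4-dihydronaphthalene-2-carboxylate | COc1cc(C2=C(C(=O)OC)[C@H](CC(C)=O)Cc3cc(OC)c(OC(C)C)c(OC)c32)cc(OC)c1OC(C)C | intermediate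
14 | methyl (1S,2R,3S)-1-[3,5-dimethoxy-4-(propan-2-yloxy)phenyl]-6,8-dimethoxy-3-(2-oxopropyl)-7-(propan-2-yloxy)-1,2,3,4-tetrahydronaphthalene-2-carboxylate (all-cis) | COc1cc([C@H]2c3c(cc(OC)c(OC(C)C)c3OC)C[C@@H](CC(C)=O)[C@H]2C(=O)OC)cc(OC)c1OC(C)C | intermediate
15 | methyl (1S,2R,3S)-3-(2,2-dimethoxypropyl)-1-[3,5-dimethoxy-4-(propan-2-yloxy)phenyl]-6,8-dimethoxy-7-(propan-2-yloxy)-1,2,3,4-tetrahydronaphthalene-2-carboxylate (not isolated) | COc1cc([C@H]2c3c(cc(OC)c(OC(C)C)c3OC)C[C@@H](CC(C)(OC)OC)[C@H]2C(=O)OC)cc(OC)c1OC(C)C | intermediate
16 | methyl (1S,2S,3S)-3-(2,2-dimethoxypropyl)-1-[3,5-dimethoxy-4-(propan-2-yloxy)phenyl]-6,8-dimethoxy-7-(propan-2-yloxy)-1,2,3,4-tetrahydronaphthalene-2-carboxylate (not isolated) | COc1cc([C@H]2c3c(cc(OC)c(OC(C)C)c3OC)C[C@@H](CC(C)(OC)OC)[C@@H]2C(=O)OC)cc(OC)c1OC(C)C | intermediate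
17 | methyl (1S,2S,3S)-1-[3,5-dimethoxy-4-(propan-2-yloxy)phenyl]-6,8-dimethoxy-3-(2-oxopropyl)-7-(propan-2-yloxy)-1,2,3,4-tetrahydronaphthalene-2-carboxylate (all-trans) | COc1cc([C@H]2c3c(cc(OC)c(OC(C)C)c3OC)C[C@@H](CC(C)=O)[C@@H]2C(=O)OC)cc(OC)c1OC(C)C | intermediate
18 | methyl (1S,2R,3R)-3-(acetoxymethyl)-1-[3,5-dimethoxy-4-(propan-2-yloxy)phenyl]-6,8-dimethoxy-7-(propan-2-yloxy)-1,2,3,4-tetrahydronaphthalene-2-carboxylate | COc1cc([C@H]2c3c(cc(OC)c(OC(C)C)c3OC)C[C@@H](COC(C)=O)[C@@H]2C(=O)OC)cc(OC)c1OC(C)C | intermediate
19 | {(1S,2R,3R)-1-[3,5-dimethoxy-4-(propan-2-yloxy)phenyl]-6,8-dimethoxy-7-(propan-2-yloxy)-1,2,3,4-tetrahydronaphthalene-2,3-diyl}dimethanol | COc1cc([C@H]2c3c(cc(OC)c(OC(C)C)c3OC)C[C@@H](CO)[C@@H]2CO)cc(OC)c1OC(C)C | intermediate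
20 | [(1S,2R,3R)-7-hydroxy-1-(4-hydroxy-3,5-dimethoxyphenyl)-3-(hydroxymethyl)-6,8-dimethoxy-1,2,3,4-tetrahydronaphthalen-2-yl]methanol | COc1cc([C@H]2c3c(cc(OC)c(O)c3OC)C[C@@H](CO)[C@@H]2CO)cc(OC)c1O | target

## Step count and least certain steps

Total: 12 steps. Longest linear sequence: 10 steps (steps 1–4, then 7–12); the boronic acid branch (steps 5 and 6) joins at step 7.

Step 7 (key step). The most likely failure is protonolysis of the alkenylnickel by the protic solvent before it has isomerised and closed the ring, which would end in simple hydroarylation of the ynoate. Lesser risks are direct conjugate arylation of the enone and poor facial selectivity at C3, because the aryl must be delivered to an alkyne carbon that carries a doubly ortho-substituted ring. Fallback: setting out from 7, the ynoate is hydrated (morpholine addition, then dilute HCl) to the β-keto ester methyl 3-{2,4-dimethoxy-6-[(2E)-4-oxopent-2-en-1-yl]-3-(propan-2-yloxy)phenyl}-3-oxopropanoate F1. An intramolecular Michael addition of its active methylene carbon to the enone, under a bifunctional cinchona-derived thiourea catalyst, would close ring B and set C3, giving the tetralone ester F2. Selective deprotonation of the β-keto ester (NaH, then Tf2O) gives the enol triflate F3, and a Suzuki–Miyaura coupling of F3 with 12 (Pd(PPh3)4, K3PO4, dioxane–H2O) returns to the route at 13.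

Step 4. Oligomerisation and Michael consumption of the propiolate may outpace coupling at the flanked iodide, and the carbonate may shift the enone double bond towards the arene through the doubly activated C4 methylene. Fallback: 6 is converted with Bu3SnOMe into methyl 3-(tributylstannyl)prop-2-ynoate F4, and a base-free Stille coupling of F4 with 5 (Pd2(dba)3, AsPh3, CuI cat., DMF, 50 °C) comes back to the route at 7.

Step 8. Hydrogen uptake at the tetrasubstituted, screened alkene may be too slow, and forcing conditions invite erosion of face selectivity or reduction of the ketone. Fallback: setting out from 13, the ketone is masked (HC(OMe)3, TsOH cat., MeOH) as the dimethyl ketal methyl (3S)-3-(2,2-dimethoxypropyl)-1-[3,5-dimethoxy-4-(propan-2-yloxy)phenyl]-6,8-dimethoxy-7-(propan-2-yloxy)-3,4-dihydronaphthalene-2-carboxylate F5. Dissolving-metal conjugate reduction of the β,β-diaryl acrylate (Mg, MeOH) should protonate C1 on the face away from the C3 arm and give the C2 epimers 15 and 16. The methoxide stage of step 9 then converges them, so the route is rejoined at 16 and carried on to 17 by the acid stage of step 9.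

Step 10. Oxygen insertion at an unactivated methyl ketone is slow, and prolonged exposure to peracid may start to oxidise the trialkoxyarene rings. Fallback: setting out from 17, acid-catalysed exchange with isopropenyl acetate (TsOH cat., reflux) gives the more substituted enol acetate methyl (1S,2S,3S)-3-[2-(acetyloxy)prop-1-en-1-yl]-1-[3,5-dimethoxy-4-(propan-2-yloxy)phenyl]-6,8-dimethoxy-7-(propan-2-yloxy)-1,2,3,4-tetrahydronaphthalene-2-carboxylate F6. Lemieux–Johnson cleavage of its C=C bond (OsO4 cat., NaIO4, 2,6-lutidine, dioxane–H2O) gives the aldehyde methyl (1S,2R,3R)-1-[3,5-dimethoxy-4-(propan-2-yloxy)phenyl]-3-formyl-6,8-dimethoxy-7-(propan-2-yloxy)-1,2,3,4-tetrahydronaphthalene-2-carboxylate F7. LiAlH4 under the conditions of step 11 reduces aldehyde and ester together and comes back to the route at 19.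

## Further compounds

F1 | step 7 | methyl 3-{2,4-dimethoxy-6-[(2E)-4-oxopent-2-en-1-yl]-3-(propan-2-yloxy)phenyl}-3-oxopropanoate | COC(=O)CC(=O)c1c(C/C=C/C(C)=O)cc(OC)c(OC(C)C)c1OC
F2 | step 7 | methyl (3S)-6,8-dimethoxy-1-oxo-3-(2-oxopropyl)-7-(propan-2-yloxy)-1,2,3,4-tetrahydronaphthalene-2-carboxylate (C2 mobile through the enol) | COC(=O)C1C(=O)c2c(OC)c(OC(C)C)c(OC)cc2C[C@H]1CC(C)=O
F3 | step 7 | methyl (3S)-6,8-dimethoxy-3-(2-oxopropyl)-7-(propan-2-yloxy)-1-(trifluoromethanesulfonyloxy)-3,4-dihydronaphthalene-2-carboxylate | COC(=O)C1=C(OS(=O)(=O)C(F)(F)F)c2c(OC)c(OC(C)C)c(OC)cc2C[C@H]1CC(C)=O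
F4 | step 4 | methyl 3-(tributylstannyl)prop-2-ynoate | CCCC[Sn](CCCC)(CCCC)C#CC(=O)OC
F5 | step 8 | methyl (3S)-3-(2,2-dimethoxypropyl)-1-[3,5-dimethoxy-4-(propan-2-yloxy)phenyl]-6,8-dimethoxy-7-(propan-2-yloxy)-3,4-dihydronaphthalene-2-carboxylate | COc1cc(C2=C(C(=O)OC)[C@H](CC(C)(OC)OC)Cc3cc(OC)c(OC(C)C)c(OC)c32)cc(OC)c1OC(C)C
F6 | step 10 | methyl (1S,2S,3S)-3-[2-(acetyloxy)prop-1-en-1-yl]-1-[3,5-dimethoxy-4-(propan-2-yloxy)phenyl]-6,8-dimethoxy-7-(propan-2-yloxy)-1,2,3,4-tetrahydronaphthalene-2-carboxylate (alkene geometry not defined) | COc1cc([C@H]2c3c(cc(OC)c(OC(C)C)c3OC)C[C@@H](C=C(C)OC(C)=O)[C@@H]2C(=O)OC)cc(OC)c1OC(C)C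
F7 | step 10 | methyl (1S,2R,3R)-1-[3,5-dimethoxy-4-(propan-2-yloxy)phenyl]-3-formyl-6,8-dimethoxy-7-(propan-2-yloxy)-1,2,3,4-tetrahydronaphthalene-2-carboxylate | COc1cc([C@H]2c3c(cc(OC)c(OC(C)C)c3OC)C[C@@H](C=O)[C@@H]2C(=O)OC)cc(OC)c1OC(C)C
A1 | alternative 1 | anti-pentane-2,4-diyl-bridged trans-7-hydroxy-1-(4-hydroxy-3,5-dimethoxyphenyl)-6,8-dimethoxy-1,2-dihydronaphthalene-2,3-dicarboxylate (tether stereocentres left unspecified in the SMILES of A1 and A2) | COc1cc([C@H]2c3c(cc(OC)c(O)c3OC)C=C3C(=O)OC(C)CC(C)OC(=O)[C@H]23)cc(OC)c1O
A2 | alternative 1 | anti-pentane-2,4-diyl bis[(2E)-3-(4-hydroxy-3,5-dimethoxyphenyl)prop-2-enoate] | COc1cc(/C=C/C(=O)OC(C)CC(C)OC(=O)/C=C/c2cc(OC)c(O)c(OC)c2)cc(OC)c1O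
A3 | alternative 2 | all-trans tetralin with silyl ether on the C2 arm and tosylate on the C3 arm | COc1cc([C@H]2c3c(cc(OC)c(O)c3OC)C[C@@H](COS(=O)(=O)c3ccc(C)cc3)[C@@H]2CO[Si](C)(C)C(C)(C)C)cc(OC)c1O
A4 | alternative 2 | acyclic diarylmethane with C1 and C2 set and two tosyloxymethyl arms on C3 | COc1cc([C@@H](c2ccc(OC)c(O)c2OC)[C@@H](CO[Si](C)(C)C(C)(C)C)C(COS(=O)(=O)c2ccc(C)cc2)COS(=O)(=O)c2ccc(C)cc2)cc(OC)c1O
A5 | alternative 3 | all-trans 1-aryl-3-silyloxymethyltetralin-2-carbaldehyde | COc1cc([C@H]2c3c(cc(OC)c(OCc4ccccc4)c3OC)C[C@@H](CO[Si](C)(C)C(C)(C)C)[C@@H]2C=O)cc(OC)c1O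
A6 | alternative 3 | p-hydroxybenzhydrol on C8a with a β-silyloxymethyl aldehyde chain on C4a (carbinol configuration not defined) | COc1cc(C(O)c2c(C[C@@H](CO[Si](C)(C)C(C)(C)C)CC=O)cc(OC)c(OCc3ccccc3)c2OC)cc(OC)c1O
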